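**Assumption:** the target SMILES defines no stereocentre and no biaryl axis, so the axis is treated as racemic or rapidly interconverting and the route delivers the racemate.

## Retrosynthetic overview
1. Disconnect the hindered biaryl bond (naphthoquinone A C6 to naphthoquinone B C8) by Suzuki–Miyaura coupling, giving bromotetralone **11** and pinacol boronate **20**.
2. After coupling, aromatise both tetralones (DDQ) and oxidise the naphthols to quinones (Fremy's salt). Add EtOH to the A-quinone by oxa-Michael addition (the B-ring OEt is already placed α to its ketone), then remove the peri O-methyl groups.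
3. The tetralones come from Friedel–Crafts succinoylation, ionic hydrogenation and PPA cyclisation. Branch A starts from o-cresol via 2,5-dimethoxytoluene, NBS bromination and peri-deoxygenation. Branch B starts from m-cresol via 4-bromo-3-methylanisole, α-ethoxylation and borylation.
4. Ring order: benzenoid rings (from the cresols), then cyclohexanone rings (PPA), then the biaryl, then the aromatic and quinone rings.

## Route

**Step 1**
Reactants: 1 o-cresol
Product: 2 2-methyl-1,4-benzoquinone
Conditions: (KSO3)2NO (Fremy's salt, 2.2 equiv), NaH2PO4, MeCN/H2O, rt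
Reagents that add atoms: water, O
Why: Teuber oxidation of a phenol with a free para position gives the p-quinone.

**Step 2**
Reactants: 2
Product: 3 2,5-dimethoxytoluene
Conditions: Na2S2O4, Et2O/H2O; then Me2SO4, NaOH, Bu4NBr, rt
Reagents that add atoms: dimethyl sulfate, COS(=O)(=O)OC
Why: Reduction to the hydroquinone followed by O-methylation (reductive methylation).

**Step 3**
Reactants: 3; 4 succinic anhydride
Product: 5 4-(2,5-dimethoxy-4-methylphenyl)-4-oxobutanoic acid
Conditions: AlCl3, CH2Cl2, 0 °C → rt
Reagents that add atoms: none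
Why: Friedel–Crafts acylation goes at the position ortho to OMe and para to Me, the most activated and least hindered site.

**Step 4**
Reactants: 5
Product: 6 4-(2,5-dimethoxy-4-methylphenyl)butanoic acid
Conditions: Et3SiH, TFA, rt
Reagents that add atoms: none
Why: Ionic hydrogenation removes the electron-rich aryl ketone oxygen and leaves the acid untouched.

**Step 5**
Reactants: 6
Product: 7 5,8-dimethoxy-7-methyl-3,4-dihydronaphthalen-1(2H)-one
Conditions: PPA, 80 °C
Reagents that add atoms: none
Why: Intramolecular Friedel–Crafts acylation closes at the only free ortho position, which is activated by the adjacent OMe.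

**Step 6**
Reactants: 7
Product: 8 6-bromo-5,8-dimethoxy-7-methyl-3,4-dihydronaphthalen-1(2H)-one
Conditions: NBS, MeCN, rt
Reagents that add atoms: N-bromosuccinimide, O=C1CCC(=O)N1Br
Why: Electrophilic bromination; C6 is the only remaining aromatic C–H, so regiochemistry is fixed.

**Step 7**
Reactants: 8
Product: 9 6-bromo-8-hydroxy-5-methoxy-7-methyl-3,4-dihydronaphthalen-1(2H)-one
Conditions: BCl3, CH2Cl2, −78 → 0 °C
Reagents that add atoms: none
Why: BCl3 chelates the ketone and cleaves only the peri OMe (C8).

**Step 8**
Reactants: 9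
Product: 10 the 8-triflate of 9 (6-bromo-5-methoxy-7-methyl-1-oxo-1,2,3,4-tetrahydronaphthalen-8-yl trifluoromethanesulfonate)
Conditions: Tf2O, pyridine, CH2Cl2, 0 °C
Reagents that add atoms: triflic anhydride, O=S(=O)(OS(=O)(=O)C(F)(F)F)C(F)(F)F
Why: O-Triflation of the phenol.

**Step 9**
Reactants: 10
Product: 11 6-bromo-5-methoxy-7-methyl-3,4-dihydronaphthalen-1(2H)-one
Conditions: Pd(OAc)2, PPh3, HCO2H, Et3N, DMF, 60 °C
Reagents that add atoms: none
Why: Pd-catalysed formate hydrodetriflation; the electron-poor peri triflate reacts in preference to the di-ortho-substituted aryl bromide, removing the C8 oxygen.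

**Step 10**
Reactants: 12 m-cresol
Product: 13 4-bromo-3-methylphenol
Conditions: NBS, MeCN, −10 °C
Reagents that add atoms: N-bromosuccinimide, O=C1CCC(=O)N1Br
Why: Electrophilic bromination is para-selective to the OH.

**Step 11**
Reactants: 13
Product: 14 4-bromo-3-methylanisole
Conditions: MeI, K2CO3, acetone, reflux
Reagents that add atoms: iodomethane, CI
Why: Williamson O-methylation.

**Step 12**
Reactants: 14; 4 succinic anhydride
Product: 15 4-(5-bromo-2-methoxy-4-methylphenyl)-4-oxobutanoic acid
Conditions: AlCl3, CH2Cl2, 0 °C → rt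
Reagents that add atoms: none
Why: The para-to-OMe position is blocked by Br, so acylation goes ortho to OMe and para to Me.

**Step 13**
Reactants: 15
Product: 16 4-(5-bromo-2-methoxy-4-methylphenyl)butanoic acid
Conditions: Et3SiH, TFA, rt
Reagents that add atoms: none
Why: Ionic hydrogenation of the aryl ketone; the aryl bromide survives.

**Step 14**
Reactants: 16
Product: 17 8-bromo-5-methoxy-7-methyl-3,4-dihydronaphthalen-1(2H)-one
Conditions: PPA, 90 °C
Reagents that add atoms: none
Why: Friedel–Crafts cyclisation has only one free ortho site, so the ketone ends up peri to Br (the future biaryl position).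

**Step 15**
Reactants: 17
Product: 18 (±)-8-bromo-2-hydroxy-5-methoxy-7-methyl-3,4-dihydronaphthalen-1(2H)-one
Conditions: LDA, THF, −78 °C; then the oxaziridine
Reagents that add atoms: 2-(phenylsulfonyl)-3-phenyloxaziridine, O=S(=O)(c1ccccc1)N1OC1c1ccccc1
Why: Enolate α-hydroxylation (Davis) occurs only at C2; the new stereocentre is racemic and is destroyed in step 19.

**Step 16**
Reactants: 18
Product: 19 (±)-8-bromo-2-ethoxy-5-methoxy-7-methyl-3,4-dihydronaphthalen-1(2H)-one
Conditions: EtI, Ag2O, CH2Cl2, rt
Reagents that add atoms: iodoethane, CCI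
Why: Silver-mediated O-ethylation of the α-ketol places the OEt next to the ketone that is peri to the aryl-bearing carbon, as in the target.

**Step 17**
Reactants: 19
Product: 20 (±)-2-ethoxy-5-methoxy-7-methyl-8-(4,4,5,5-tetramethyl-1,3,2-dioxaborolan-2-yl)-3,4-dihydronaphthalen-1(2H)-one
Conditions: B2pin2, XPhos-Pd-G2, KOAc, dioxane, 100 °C
Reagents that add atoms: bis(pinacolato)diboron, CC1(C)OB(OC1(C)C)B1OC(C)(C)C(C)(C)O1
Why: Miyaura borylation of the electron-poor aryl bromide (ortho to a ketone).

**Step 18**
Reactants: 11; 20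
Product: 21 bis-tetralone (A C6 joined to B C8)
Conditions: Pd2(dba)3, SPhos, K3PO4, toluene/H2O, 110 °C
Reagents that add atoms: none
Why: Suzuki–Miyaura coupling with a bulky biaryl phosphine builds the tetra-ortho-substituted biaryl; the axis is formed racemic and the C2 stereocentre is untouched.

**Step 19**
Reactants: 21
Product: 22 bis(1-naphthol)
Conditions: DDQ (2.4 equiv), dioxane, 100 °C
Reagents that add atoms: none
Why: Dehydrogenative aromatisation of each α-tetralone through its enol; this also removes the C2 stereocentre.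

**Step 20**
Reactants: 22
Product: 23 bis(1,4-naphthoquinone); A-ring unsubstituted at C2/C3, B-ring 2-OEt
Conditions: Fremy's salt (4.5 equiv), NaH2PO4, MeCN/H2O/acetone, rt
Reagents that add atoms: water, O
Why: Teuber oxidation of each 1-naphthol at its free para carbon gives the 1,4-quinone.

**Step 21**
Reactants: 23
Product: 24 bis-quinone carrying both ethoxy groups (5,5'-dimethoxy)
Conditions: EtOH, cat. CeCl3·7H2O, THF, rt, air; then Ag2O
Reagents that add atoms: ethanol, CCO
Why: Oxa-Michael addition followed by reoxidation. In the A-ring the non-H-bonded peri OMe deactivates C4=O, so EtOH adds β to C1=O, at C3. The B-ring vinylogous ester (2-OEt) is far less electrophilic, so it is not attacked.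

**Step 22**
Reactants: 24
Product: 25 2,3'-diethoxyisodiospyrin (target)
Conditions: BCl3 (4 equiv), CH2Cl2, −78 → 0 °C; aq. work-up
Reagents that add atoms: none
Why: Chelation-controlled cleavage of the two peri methyl ethers gives the H-bonded peri phenols.

## Compound list
1 | o-cresol | Cc1ccccc1O | starting material
2 | 2-methyl-1,4-benzoquinone | CC1=CC(=O)C=CC1=O | intermediate
3 | 2,5-dimethoxytoluene | Cc1cc(OC)ccc1OC | intermediate
4 | succinic anhydride | O=C1CCC(=O)O1 | starting material
5 | 4-(2,5-dimethoxy-4-methylphenyl)-4-oxobutanoic acid | COc1cc(C)c(OC)cc1C(=O)CCC(=O)O | intermediate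
6 | 4-(2,5-dimethoxy-4-methylphenyl)butanoic acid | COc1cc(C)c(OC)cc1CCCC(=O)O | intermediate
7 | 5,8-dimethoxy-7-methyl-1-tetralone | O=C1CCCc2c(OC)cc(C)c(OC)c12 | intermediate
8 | 6-bromo-5,8-dimethoxy-7-methyl-1-tetralone | O=C1CCCc2c(OC)c(Br)c(C)c(OC)c12 | intermediate
9 | 6-bromo-8-hydroxy-5-methoxy-7-methyl-1-tetralone | O=C1CCCc2c(OC)c(Br)c(C)c(O)c12 | intermediate
10 | 8-triflate of 9 | O=C1CCCc2c(OC)c(Br)c(C)c(OS(=O)(=O)C(F)(F)F)c12 | intermediate
11 | 6-bromo-5-methoxy-7-methyl-1-tetralone | O=C1CCCc2c(OC)c(Br)c(C)cc12 | intermediate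
12 | m-cresol | Cc1cccc(O)c1 | starting material
13 | 4-bromo-3-methylphenol | Cc1cc(O)ccc1Br | intermediate
14 | 4-bromo-3-methylanisole | Cc1cc(OC)ccc1Br | intermediate
15 | 4-(5-bromo-2-methoxy-4-methylphenyl)-4-oxobutanoic acid | COc1cc(C)c(Br)cc1C(=O)CCC(=O)O | intermediate
16 | 4-(5-bromo-2-methoxy-4-methylphenyl)butanoic acid | COc1cc(C)c(Br)cc1CCCC(=O)O | intermediate
17 | 8-bromo-5-methoxy-7-methyl-1-tetralone | O=C1CCCc2c(OC)cc(C)c(Br)c12 | intermediate
18 | (±)-8-bromo-2-hydroxy-5-methoxy-7-methyl-1-tetralone | O=C1C(O)CCc2c(OC)cc(C)c(Br)c12 | intermediate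
19 | (±)-8-bromo-2-ethoxy-5-methoxy-7-methyl-1-tetralone | O=C1C(OCC)CCc2c(OC)cc(C)c(Br)c12 | intermediate
20 | (±)-2-ethoxy-5-methoxy-7-methyl-8-Bpin-1-tetralone | O=C1C(OCC)CCc2c(OC)cc(C)c(B3OC(C)(C)C(C)(C)O3)c12 | intermediate
21 | bis-tetralone biaryl | O=C1CCCc2c(OC)c(-c3c(C)cc(OC)c4c3C(=O)C(OCC)CC4)c(C)cc12 | intermediate
22 | bis(1-naphthol) biaryl | Oc1cccc2c(OC)c(-c3c(C)cc(OC)c4ccc(OCC)c(O)c34)c(C)cc12 | intermediate
23 | bis(1,4-naphthoquinone) biaryl | O=C1C=CC(=O)c2c(OC)c(-c3c(C)cc(OC)c4C(=O)C=C(OCC)C(=O)c34)c(C)cc12 | intermediate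
24 | diethoxy bis-quinone, 5,5'-di-O-methyl | O=C1C=C(OCC)C(=O)c2c(OC)c(-c3c(C)cc(OC)c4C(=O)C=C(OCC)C(=O)c34)c(C)cc12 | intermediate
25 | 2,3'-diethoxyisodiospyrin | CCOC1=CC(=O)c2cc(C)c(-c3c(C)cc(O)c4c3C(=O)C(OCC)=CC4=O)c(O)c2C1=O | target

## Totals
- Total steps: 22.
- Longest linear sequence: 14 (steps 1–9, 18, 19, 20, 21, 22), which is 64% of the total.

## Three steps most likely to fail
1. **Step 21 (regioselective EtOH addition to the A-quinone).** The twisted, doubly flanked peri OMe may give a C2/C3 mixture. Fallback: build the A-half with its ketone peri to OMe by Parham cyclisation of an ortho-bromoanisole carrying a tethered ester, then set the OEt by the Davis/EtI α-ethoxylation used in steps 15–16, so no Michael step is needed.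
2. **Step 18 (tetra-ortho-substituted Suzuki coupling).** Fallback: switch to Stille coupling, using the aryl stannane made from **19** and bromide **11** with Pd/CuI, which tolerates hindered partners better than boron.
3. **Step 14 (PPA cyclisation onto a ring position flanked by Br).** Fallback: use tetralone **7** as the B-half precursor. Do the α-hydroxylation/ethylation on it, then BCl3 peri-demethylation and triflation, and couple that B-half triflate with an A-half boronate made from **11**; this avoids the bromo-tetralone cyclisation.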